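# Proposed synthesis of CNP0141808.1 by aryne insertion into a chiral carboxylic acid

## Analysis of the target

Target 28 is a 2-hydroxychroman-4-one. Ring A is a benzene ring without a free position (C5 OH, C6 OMe, C7 OH, C8 CH3, C8a bound to O1, C4a bound to the C4 carbonyl). Ring C is a six-membered cyclic hemiacetal (O1–C2(OH)–C3–C4=O). C3 carries an exocyclic carbinol carbon, called C9 here, which bears a hydroxyl group and the 4-hydroxyphenyl ring B.

There are three stereocentres: C2 (S), C3 (R) and C9 (S). C3 and C9 form a syn-aldol pair: with the chain C4–C3–C9–aryl drawn as a zigzag, C2 and O9 lie on the same side. The C2 hydroxyl is trans to the C3 side chain on ring C and, being hemiacetalic, is configurationally mobile.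

The molecule is fragile in several ways:
- The lactol can open to a β-keto aldehyde whose C3 hydrogen is very acidic, which threatens the C3 configuration.
- The lactol can lose water across C2–C3 to give a chromone.
- C3–C9 is the bond of a β-hydroxy ketone and can cleave by retro-aldol reaction.
- C9 is a para-hydroxybenzylic alcohol, prone to ionisation (quinone methide) and to hydrogenolysis.
- Ring A is an oxidisable polyphenol.

The difficulties are the hexasubstituted ring A with four differentiated oxygens, the attachment of an α-branched, epimerisable acyl group to C4a between two oxygen-bearing carbons, and the need to close ring C through O8a and never through O5.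

The strategy rests on one feature. C4a and C8a are neighbours, they carry the C4 carbonyl carbon and O1, and they are flanked by the C5 oxygen and the C8 methyl group. This is the substitution pattern left when a carboxylic acid adds across an unsymmetrical aryne C4a≡C8a.

## Retrosynthetic reasoning

Target 28 is traced to the tribenzyl ether 27 by cutting the three benzyl–oxygen bonds at O5, O7 and O4′. This cut is placed last because the forward reaction is a neutral hydrogenolysis. The polyphenol and the para-hydroxybenzylic alcohol then appear only in the final operation and meet neither acid, base nor fluoride.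

Compound 27 comes from the silyl ether 26 by cutting the O9–Si bond. The silyl group is needed earlier to block retro-aldol cleavage and O-arylation. It is removed while every phenol is still benzylated, so that no phenoxide can assist loss of the C9 oxygen.

Lactol 26 is opened at the hemiacetal bond O1–C2 to the keto aldehyde 25, and the formyl carbon of 25 is traced to the terminal alkene of ketone 23. Carrying C2 as a vinyl group keeps it inert through the basic, hot aryne step. Because O8a is the only free phenol in 23, the forward ring closure can go one way only.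

Ketone 23 is cut at two bonds at once, C4a–C4 and C8a–O1, giving the aryne 22 (from silyl triflate 11) and the carboxylic acid 20. The cut is made here because both bonds sit on adjacent ring carbons, and a carboxylate can deliver its oxygen and then its acyl carbon to the two ends of an aryne. This avoids an intermolecular acylation of a crowded, electron-rich ring with an epimerisable acyl donor. It also fixes O1 on C8a by mechanism. The forward reaction must add the oxygen at C8a, not C4a, and must transfer the acyl group before the aryl anion is protonated.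

Acid 20 is cut at the C3–C9 bond, through the silyl ether 18 and the aldol adduct 17, to the N-crotonyl imide 14 and aldehyde 15. Imide 14 comes from auxiliary 12 and acid chloride 13. An auxiliary-controlled syn-aldol reaction of a dienolate sets C3 and C9 together and delivers the vinyl group at the same time.

Silyl triflate 11 is cut at C4a–Si and O8a–S to the bromophenol 8. Forward, silicon is moved from oxygen to carbon after bromine–lithium exchange and the phenoxide is then triflated. Compound 8 loses its bromine atom to give phenol 7, whose only unsubstituted ring carbon is C4a.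

Phenol 7 is cut at the C6–O bond through the quinone monoketal 6 to phenol 5. Oxidative dearomatisation puts the new oxygen para to the free O8a hydroxyl and leaves it as a methyl ether, while O8a ends up free. Alkylation of the corresponding hydroquinone would not achieve this differentiation.

Phenol 5 is traced through aldehyde 2 to the symmetrical starting material 1. The formyl group of 1 does two jobs. Its hydrogen bond keeps one ortho hydroxyl (the later O8a) out of the benzylation, and its reduction supplies the C8 methyl group.

## Alternatives that were turned down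

Alternative 1: Ring A is disconnected at C4a–C8a and traced to the squarate-derived cyclobutenone A2. On heating, A2 would open to the dienylketene A3. Six-electron ring closure and tautomerisation would then give phenol A1, with O8a free, C4a unsubstituted and O5, O6 and O7 as ethyl, methyl and isopropyl ethers.
- For: every substituent of ring A is placed by construction, with no reliance on the regiochemistry of aromatic substitution or dearomatisation. On this point it is at least as secure as steps 1 to 4 of the chosen route.
- Against: it stops at A1. The C4a–C4 bond, ring C and both stereocentres are still missing, and A1 would have to be turned into an aryne precursor like 11 or acylated directly with an epimerisable acyl donor.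
- Against: the ethyl and isopropyl ethers at O5 and O7 would need Lewis-acid cleavage that the lactol and the benzylic alcohol cannot survive. Exchanging them for benzyl groups costs steps.
- Against: A2 itself needs several low-temperature organometallic additions to a squaric ester.
- Comparison: this is another way to a compound of type 7, not another solution to the bond that matters. The chosen route reaches 7 in four steps and then forms C4a–C4 and C8a–O1 in one operation.

Alternative 2: The O1–C8a bond is made by oxygen insertion, and ring C is traced to the 3-hydroperoxyindan-1-one A5. Under mild acid the aryl carbon C8a would migrate to the inner peroxide oxygen, and hydration of the resulting cyclic oxocarbenium ion would give the tetrasilylated lactol A4.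
- For: the ring expansion delivers the lactol at the right oxidation level, puts O1 on C8a by necessity and never passes through a free keto aldehyde. On that last point it is stronger than the chosen route, which forms 25 transiently.
- Against: A5 must first be built as an indanone with the C3 and C9 centres in the right absolute and relative configuration. An aldol reaction on an indanone enolate offers no dependable control of this kind.
- Against: A5 is a β-peroxy ketone that can eliminate to an indenone and destroy C3.
- Against: the acid needed for the rearrangement also ionises the para-silyloxybenzylic silyl ether, and the acyl group ortho to the migrating carbon lowers its migratory aptitude.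
- Comparison: the chosen strategy takes C3 and C9 from a reliable auxiliary aldol, joins two fragments of similar size and needs no acid.

Alternative 3: Ring C is disconnected at C4–C3 and O1–C2. Irradiation of the benzodioxinone A7 would release the quinoketene A9, which would add as a heterodiene across the enol ether double bond of the dioxasiline A8 to give the silylene-bridged tricycle A6.
- For: this is the most convergent plan. It closes ring C and forms both bonds in one step, keeps O2 and O9 tied so that no β-keto aldehyde ever appears, and needs only a global desilylation afterwards. On step economy after the key step it is stronger than the chosen route.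
- For: the stereochemistry is coherent. In A6 the C3–C4 bond is trans to the aryl group on the silylene ring, so the ketene must attack the enol ether face away from the aryl group, which is the sterically expected face. The cis ring fusion gives the 2-epi configuration while tied, and this would correct itself by anomerisation after desilylation.
- Against: photogenerated quinoketenes are normally captured by heteroatom nucleophiles. Cycloaddition with an enol ether must compete with [2+2] addition and dimerisation.
- Against: the product is an aryl ketone exposed to the same light.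
- Against: enantiopure A8 is not a simple compound, and the final cleavage of five Si–O bonds exposes the free polyphenol to fluoride.
- Comparison: the chosen route is longer after the key step, but every bond is formed by a thermal reaction of established type.

Key step: step 11

Assumption on the chemistry: C2 is a hemiacetal carbon that equilibrates by ring opening, so its configuration is taken to settle thermodynamically at the 2,3-trans arrangement drawn in the target.

## Route

### Ring A: steps 1 to 6

Step 1
Reactants: 1 2,4,6-trihydroxybenzaldehyde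
Product: 2 2,4-bis(benzyloxy)-6-hydroxybenzaldehyde
Conditions: BnBr (2.1 equiv), K2CO3, DMF, 0 °C to rt
Reagents that add atoms: benzyl bromide, BrCc1ccccc1
Why: Williamson etherification; the hydroxyl hydrogen-bonded to the formyl group is the least nucleophilic, so two equivalents of halide should stop at the dibenzyl ether and leave one ortho hydroxyl (the later O8a) free, the two ortho hydroxyls of 1 being equivalent.

Step 2
Reactants: 2 2,4-bis(benzyloxy)-6-hydroxybenzaldehyde
Product: 5 3,5-bis(benzyloxy)-2-methylphenol, via aryl ethyl carbonate 3 (not isolated), via ortho-quinone methide 4 (not isolated)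
Conditions: ClCO2Et, Et3N, THF, 0 °C; then NaBH4, H2O, 0 °C to rt
Reagents that add atoms: none
Why: Reductive deoxygenation of a salicylaldehyde; hydride reduces the formyl group of 3, the carbonate shifts to the benzylic oxygen and is expelled by the phenoxide, and 4 takes a second hydride at its exocyclic carbon, so CHO becomes the C8 methyl group and the phenol returns free.

Step 3
Reactants: 5 3,5-bis(benzyloxy)-2-methylphenol
Product: 6 3,5-bis(benzyloxy)-4,4-dimethoxy-2-methylcyclohexa-2,5-dien-1-one
Conditions: PhI(OAc)2 (2.2 equiv), MeOH, 0 °C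
Reagents that add atoms: methanol, CO
Why: Oxidative dearomatisation of a phenol by a trivalent iodine reagent; methanol should attack para to the phenol oxygen (C6), and a second oxidation of the now more electron-rich ring gives the para-quinone monoketal, which marks C6 as the methoxylated carbon while C8a becomes the carbonyl.

Step 4
Reactants: 6 quinone monoketal
Product: 7 3,5-bis(benzyloxy)-4-methoxy-2-methylphenol
Conditions: Zn dust, AcOH, THF, 0 °C
Reagents that add atoms: none
Why: Reductive aromatisation of a quinone monoketal; two-electron reduction of the dienone and loss of one methoxide from C6 should give the para-methoxyphenol with O6 methylated and O8a free.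

Step 5
Reactants: 7 3,5-bis(benzyloxy)-4-methoxy-2-methylphenol
Product: 8 3,5-bis(benzyloxy)-2-bromo-4-methoxy-6-methylphenol
Conditions: NBS, CH2Cl2, −78 to 0 °C, dark
Reagents that add atoms: N-bromosuccinimide, O=C1CCC(=O)N1Br
Why: Electrophilic aromatic bromination; C4a is the only unsubstituted carbon of ring A and is ortho to the phenol, so the site is unambiguous, and low temperature without light should suppress benzylic bromination and oxidation of the ring.

Step 6
Reactants: 8 3,5-bis(benzyloxy)-2-bromo-4-methoxy-6-methylphenol
Product: 11 3,5-bis(benzyloxy)-4-methoxy-6-methyl-2-(trimethylsilyl)phenyl trifluoromethanesulfonate, via aryl trimethylsilyl ether 9 (not isolated), via lithium 2-silylphenoxide 10 (not isolated)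
Conditions: (Me3Si)2NH, THF, 65 °C, then evaporation; n-BuLi, THF, −78 °C; Tf2O, −78 to 0 °C
Reagents that add atoms: hexamethyldisilazane, C[Si](C)(C)N[Si](C)(C)C; trifluoromethanesulfonic anhydride, O=S(=O)(OS(=O)(=O)C(F)(F)F)C(F)(F)F
Why: Standard preparation of a 2-silylaryl triflate; O-silylation, bromine–lithium exchange at −78 °C (faster than deprotonation of the benzyl ethers) and retro-Brook shift of silicon from oxygen to C4a give 10, which is triflated on oxygen.

### Acid fragment: steps 7 to 10

Step 7
Reactants: 12 (S)-4-benzyl-1,3-oxazolidin-2-one; 13 (E)-but-2-enoyl chloride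
Product: 14 (S)-4-benzyl-3-[(E)-but-2-enoyl]-1,3-oxazolidin-2-one
Conditions: n-BuLi, THF, −78 °C; then 13, −78 to 0 °C
Reagents that add atoms: none
Why: N-acylation of the lithiated oxazolidinone with an acid chloride, the usual entry to N-enoyl imides.

Step 8
Reactants: 14 N-crotonyl imide; 15 4-(benzyloxy)benzaldehyde
Product: 17 (S)-4-benzyl-3-[(2S)-2-[(S)-[4-(benzyloxy)phenyl](hydroxy)methyl]but-3-enoyl]-1,3-oxazolidin-2-one, via boron dienolate 16 (not isolated)
Conditions: Bu2BOTf, Et3N, CH2Cl2, −78 to 0 °C; 15, −78 to 0 °C; H2O2, pH 7 buffer, MeOH, 0 °C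
Reagents that add atoms: none
Why: Evans syn-aldol reaction of an N-crotonyl imide; soft enolisation removes a γ-hydrogen to give the Z-configured dienolate 16, which reacts at its α-carbon through a chair Zimmerman–Traxler transition state, so the Z geometry sets the syn relationship and the benzyl group of the auxiliary shields one face, giving (S) at both new centres (C3 and C9 of the target).

Step 9
Reactants: 17 aldol adduct
Product: 18 (S)-4-benzyl-3-[(2S)-2-[(S)-[4-(benzyloxy)phenyl][(tert-butyldimethylsilyl)oxy]methyl]but-3-enoyl]-1,3-oxazolidin-2-one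
Conditions: TBSOTf, 2,6-lutidine, CH2Cl2, −78 to 0 °C
Reagents that add atoms: tert-butyldimethylsilyl trifluoromethanesulfonate, CC(C)(C)[Si](C)(C)OS(=O)(=O)C(F)(F)F
Why: Silylation of a hindered secondary alcohol with a silyl triflate; the ether blocks retro-aldol cleavage and keeps O9 from adding to the aryne later.

Step 10
Reactants: 18 silyl ether of the aldol adduct
Product: 20 (2S)-2-[(S)-[4-(benzyloxy)phenyl][(tert-butyldimethylsilyl)oxy]methyl]but-3-enoic acid, via peroxy acid 19 (not isolated)
Conditions: LiOH, H2O2, THF/H2O, 0 °C; then Na2SO3; dilute HCl to pH 4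
Reagents that add atoms: hydrogen peroxide, OO
Why: Hydroperoxide cleavage of the N-acyl oxazolidinone; the weakly basic hydroperoxide anion attacks the exocyclic carbonyl, so the α-centre and the β,γ-double bond should be kept, sulfite reduces 19 to the acid and auxiliary 12 is recovered.

### Key step and endgame: steps 11 to 14

Step 11
Reactants: 20 acid; 11 silyl triflate
Product: 23 (2S)-1-[2,4-bis(benzyloxy)-6-hydroxy-3-methoxy-5-methylphenyl]-2-[(S)-[4-(benzyloxy)phenyl][(tert-butyldimethylsilyl)oxy]methyl]but-3-en-1-one, via caesium carboxylate 21 (not isolated), via aryne 22 (not isolated)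
Conditions: 20, Cs2CO3 (0.5 equiv), MeOH, then azeotropic drying (toluene); 11 (1.3 equiv), CsF (3 equiv), THF, sealed tube, 100 °C; dilute HCl work-up
Reagents that add atoms: none
Why: Fluoride removes the silyl group of 11 and the triflate leaves, giving aryne 22 (C4a≡C8a). The carboxylate oxygen of 21 adds to C8a, and the aryl anion formed at C4a attacks the neighbouring ester carbonyl (4-exo-trig) to a four-membered alkoxide that opens to the ketone on C4a and the phenoxide on C8a, a net acyl shift from oxygen to carbon. The closest known reaction type is the formal insertion of fluoride-generated arynes into the C–O bond of carboxylic acids to give ortho-hydroxyaryl ketones. No ring is closed in the product, the four-membered ring being transient, and no stereocentre is created, C3 and C9 arriving with the acid. The step needs regioselective addition of oxygen at C8a; the C5 benzyloxy group distorts and polarises the aryne so that the nucleophile attacks the remote carbon and the charge develops at C4a next to the withdrawing C–O bond, the weak opposing effects of the C6 and C7 oxygens should cancel, and the C8 methyl group is only a small steric cost. It also needs acyl transfer to outrun protonation of the aryl anion, which is why the acid is used as its dried caesium salt with no other proton source. Epimerisation at C3, conjugation of the vinyl group and loss of the C9 silyloxy group should be held back because the product sits in the flask as its caesium phenoxide, a vinylogous carboxylate whose α-hydrogen is much less acidic than that of the free ketone.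

Step 12
Reactants: 23 ortho-hydroxyaryl vinyl ketone
Product: 26 (2S,3R)-5,7-bis(benzyloxy)-3-[(S)-[4-(benzyloxy)phenyl][(tert-butyldimethylsilyl)oxy]methyl]-2-hydroxy-6-methoxy-8-methyl-2,3-dihydro-4H-chromen-4-one, via diol 24 (not isolated), via keto aldehyde 25 (not isolated)
Conditions: OsO4 (2 mol %), NaIO4 (4 equiv), 2,6-lutidine, dioxane/H2O, 0 °C to rt
Reagents that add atoms: osmium tetroxide, O=[Os](=O)(=O)=O (oxygen replenished by sodium periodate, [Na+].[O-]I(=O)(=O)=O)
Why: Lemieux–Johnson cleavage of the terminal alkene; aldehyde 25 should be captured at once by the only free phenol (O8a) in a 6-exo-trig hemiacetalisation that closes ring C, and C2 settles by ring–chain equilibration with its hydroxyl trans to the C3 side chain (pseudo-axial anomeric hydroxyl anti to the neighbouring substituent).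

Step 13
Reactants: 26 silylated lactol
Product: 27 (2S,3R)-5,7-bis(benzyloxy)-3-[(S)-[4-(benzyloxy)phenyl](hydroxy)methyl]-2-hydroxy-6-methoxy-8-methyl-2,3-dihydro-4H-chromen-4-one
Conditions: Bu4NF, AcOH (1:1), THF, 0 °C to rt
Reagents that add atoms: none
Why: Fluoride cleavage of the secondary silyl ether; acetic acid keeps the medium near neutral so that the C9 alkoxide does not persist (no retro-aldol) and the lactol is not dehydrated, and all phenols are still benzylated so that none can assist ionisation at C9.

Step 14
Reactants: 27 tribenzyl lactol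
Product: 28 (2S,3R)-2,5,7-trihydroxy-3-[(S)-hydroxy(4-hydroxyphenyl)methyl]-6-methoxy-8-methyl-2,3-dihydro-4H-chromen-4-one
Conditions: H2 (1 atm), 10% Pd/C, EtOAc, rt, stopped at full debenzylation
Reagents that add atoms: none
Why: Hydrogenolysis of three aryl benzyl ethers under neutral conditions; aryl benzyl ethers are cleaved much faster than the secondary benzylic alcohol at C9, the hydrogen-bonded aryl ketone or the lactol, so no stereocentre is touched.

## Compound list

1 | 2,4,6-trihydroxybenzaldehyde | O=Cc1c(O)cc(O)cc1O | starting material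
2 | 2,4-bis(benzyloxy)-6-hydroxybenzaldehyde | O=Cc1c(O)cc(OCc2ccccc2)cc1OCc1ccccc1 | intermediate
3 | 3,5-bis(benzyloxy)-2-formylphenyl ethyl carbonate | CCOC(=O)Oc1cc(OCc2ccccc2)cc(OCc2ccccc2)c1C=O | intermediate
4 | 3,5-bis(benzyloxy)-6-methylidenecyclohexa-2,4-dien-1-one | C=C1C(=O)C=C(OCc2ccccc2)C=C1OCc1ccccc1 | intermediate
5 | 3,5-bis(benzyloxy)-2-methylphenol | Cc1c(O)cc(OCc2ccccc2)cc1OCc1ccccc1 | intermediate
6 | 3,5-bis(benzyloxy)-4,4-dimethoxy-2-methylcyclohexa-2,5-dien-1-one | CC1=C(OCc2ccccc2)C(OC)(OC)C(OCc2ccccc2)=CC1=O | intermediate
7 | 3,5-bis(benzyloxy)-4-methoxy-2-methylphenol | COc1c(OCc2ccccc2)cc(O)c(C)c1OCc1ccccc1 | intermediate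
8 | 3,5-bis(benzyloxy)-2-bromo-4-methoxy-6-methylphenol | COc1c(OCc2ccccc2)c(Br)c(O)c(C)c1OCc1ccccc1 | intermediate
9 | [3,5-bis(benzyloxy)-2-bromo-4-methoxy-6-methylphenoxy]trimethylsilane | COc1c(OCc2ccccc2)c(Br)c(O[Si](C)(C)C)c(C)c1OCc1ccccc1 | intermediate
10 | lithium 3,5-bis(benzyloxy)-4-methoxy-6-methyl-2-(trimethylsilyl)phenolate | [Li+].[O-]c1c(C)c(OCc2ccccc2)c(OC)c(OCc2ccccc2)c1[Si](C)(C)C | intermediate
11 | 3,5-bis(benzyloxy)-4-methoxy-6-methyl-2-(trimethylsilyl)phenyl trifluoromethanesulfonate | COc1c(OCc2ccccc2)c(C)c(OS(=O)(=O)C(F)(F)F)c([Si](C)(C)C)c1OCc1ccccc1 | intermediate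
12 | (S)-4-benzyl-1,3-oxazolidin-2-one | O=C1OC[C@H](Cc2ccccc2)N1 | starting material
13 | (E)-but-2-enoyl chloride | C/C=C/C(Cl)=O | starting material
14 | (S)-4-benzyl-3-[(E)-but-2-enoyl]-1,3-oxazolidin-2-one | C/C=C/C(=O)N1C(=O)OC[C@@H]1Cc1ccccc1 | intermediate
15 | 4-(benzyloxy)benzaldehyde | O=Cc1ccc(OCc2ccccc2)cc1 | starting material
16 | (S)-4-benzyl-3-[(1Z)-1-[(dibutylboranyl)oxy]buta-1,3-dien-1-yl]-1,3-oxazolidin-2-one | CCCCB(CCCC)O/C(=C\C=C)N1C(=O)OC[C@@H]1Cc1ccccc1 | intermediate
17 | (S)-4-benzyl-3-[(2S)-2-[(S)-[4-(benzyloxy)phenyl](hydroxy)methyl]but-3-enoyl]-1,3-oxazolidin-2-one | C=C[C@@H]([C@H](O)c1ccc(OCc2ccccc2)cc1)C(=O)N1C(=O)OC[C@@H]1Cc1ccccc1 | intermediate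
18 | (S)-4-benzyl-3-[(2S)-2-[(S)-[4-(benzyloxy)phenyl][(tert-butyldimethylsilyl)oxy]methyl]but-3-enoyl]-1,3-oxazolidin-2-one | C=C[C@@H]([C@H](O[Si](C)(C)C(C)(C)C)c1ccc(OCc2ccccc2)cc1)C(=O)N1C(=O)OC[C@@H]1Cc1ccccc1 | intermediate
19 | (2S)-2-[(S)-[4-(benzyloxy)phenyl][(tert-butyldimethylsilyl)oxy]methyl]but-3-eneperoxoic acid | C=C[C@@H]([C@H](O[Si](C)(C)C(C)(C)C)c1ccc(OCc2ccccc2)cc1)C(=O)OO | intermediate
20 | (2S)-2-[(S)-[4-(benzyloxy)phenyl][(tert-butyldimethylsilyl)oxy]methyl]but-3-enoic acid | OC(=O)[C@H]([C@H](O[Si](C)(C)C(C)(C)C)c1ccc(OCc2ccccc2)cc1)C=C | intermediate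
21 | caesium (2S)-2-[(S)-[4-(benzyloxy)phenyl][(tert-butyldimethylsilyl)oxy]methyl]but-3-enoate | [Cs+].[O-]C(=O)[C@H]([C@H](O[Si](C)(C)C(C)(C)C)c1ccc(OCc2ccccc2)cc1)C=C | intermediate
22 | 3,5-bis(benzyloxy)-4-methoxy-6-methylbenzyne (triple bond C4a≡C8a) | COC1=C(OCc2ccccc2)C#CC(C)=C1OCc1ccccc1 | intermediate
23 | (2S)-1-[2,4-bis(benzyloxy)-6-hydroxy-3-methoxy-5-methylphenyl]-2-[(S)-[4-(benzyloxy)phenyl][(tert-butyldimethylsilyl)oxy]methyl]but-3-en-1-one | COc1c(OCc2ccccc2)c(C)c(O)c(c1OCc1ccccc1)C(=O)[C@H]([C@H](O[Si](C)(C)C(C)(C)C)c1ccc(OCc2ccccc2)cc1)C=C | intermediate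
24 | (2S)-1-[2,4-bis(benzyloxy)-6-hydroxy-3-methoxy-5-methylphenyl]-2-[(S)-[4-(benzyloxy)phenyl][(tert-butyldimethylsilyl)oxy]methyl]-3,4-dihydroxybutan-1-one (both epimers at the new carbinol) | COc1c(OCc2ccccc2)c(C)c(O)c(c1OCc1ccccc1)C(=O)[C@H]([C@H](O[Si](C)(C)C(C)(C)C)c1ccc(OCc2ccccc2)cc1)C(O)CO | intermediate
25 | (2R)-3-[2,4-bis(benzyloxy)-6-hydroxy-3-methoxy-5-methylphenyl]-2-[(S)-[4-(benzyloxy)phenyl][(tert-butyldimethylsilyl)oxy]methyl]-3-oxopropanal | COc1c(OCc2ccccc2)c(C)c(O)c(c1OCc1ccccc1)C(=O)[C@H]([C@H](O[Si](C)(C)C(C)(C)C)c1ccc(OCc2ccccc2)cc1)C=O | intermediate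
26 | (2S,3R)-5,7-bis(benzyloxy)-3-[(S)-[4-(benzyloxy)phenyl][(tert-butyldimethylsilyl)oxy]methyl]-2-hydroxy-6-methoxy-8-methyl-2,3-dihydro-4H-chromen-4-one | COc1c(OCc2ccccc2)c(C)c2c(c1OCc1ccccc1)C(=O)[C@H]([C@H](O[Si](C)(C)C(C)(C)C)c1ccc(OCc3ccccc3)cc1)[C@@H](O)O2 | intermediate
27 | (2S,3R)-5,7-bis(benzyloxy)-3-[(S)-[4-(benzyloxy)phenyl](hydroxy)methyl]-2-hydroxy-6-methoxy-8-methyl-2,3-dihydro-4H-chromen-4-one | COc1c(OCc2ccccc2)c(C)c2c(c1OCc1ccccc1)C(=O)[C@H]([C@H](O)c1ccc(OCc3ccccc3)cc1)[C@@H](O)O2 | intermediate
28 | (2S,3R)-2,5,7-trihydroxy-3-[(S)-hydroxy(4-hydroxyphenyl)methyl]-6-methoxy-8-methyl-2,3-dihydro-4H-chromen-4-one | COc1c(O)c(C)c2c(c1O)C(=O)[C@H]([C@H](O)c1ccc(O)cc1)[C@@H](O)O2 | target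

## Step count and risks

Total: 14 steps. Longest linear sequence: 10 steps (1 to 6, then 11 to 14); the acid branch contributes steps 7 to 10.

**Step 11 (key step).** Several things can go wrong.
- The aryl anion may be protonated before the acyl group moves, leaving only the aryl ester.
- The carboxylate may add at C4a if the methyl group at C8 hinders C8a more than expected.
- Hot fluoride may remove the C9 silyl group.
- Base may move the double bond into conjugation or epimerise C3 once the ketone is formed.

Fallback from 8 and 20, returning at 23: the phenol 8 would be esterified with acid 20 (DCC, DMAP, CH2Cl2) to the bromoaryl ester F1. Bromine–lithium exchange with t-BuLi in THF/Et2O at −100 °C would then put the carbanion on C4a, from where it takes the acyl group from the neighbouring oxygen (anionic Fries-type 1,3-shift) to give 23. This forms the same C4a–C4 bond without an aryne and without fluoride.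

**Step 3.** Methanol may attack the ortho carbon C4a instead of C6, or traces of water may lead to the quinone instead of the ketal. The crowding of C6 by two benzyloxy groups is the reason for concern.

Fallback from 5, returning at 7:
- Oxidation of 5 with (KSO3)2NO would give the para-quinone F2.
- Na2S2O4 would reduce it to the hydroquinone F3.
- Pivaloyl chloride in pyridine would acylate the less hindered O8a hydroxyl to the monopivalate F4.
- MeI and K2CO3 in acetone would methylate O6 to the methyl ether pivalate F5.
- NaOMe in MeOH would release 7.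

**Step 12.** Three problems are possible.
- Periodate may oxidise the electron-rich para-methoxyphenol of ring A before or after the alkene is cleaved.
- Keto aldehyde 25 may enolise before the phenol captures it, with loss of configuration at C3.
- Lactol 26 may dehydrate to the chromone.

Fallback from 23, returning at 26: the phenol would be silylated (TESOTf, 2,6-lutidine) to the aryl triethylsilyl ether F6. The vinyl group would be cleaved under the same OsO4/NaIO4 conditions, now without an oxidisable phenol, to the silylated keto aldehyde F7. Bu4NF/AcOH at −40 °C would then remove only the aryl silyl group, so that the phenol closes onto the aldehyde as it appears and gives 26. F7 has no internal trap for its aldehyde and is therefore more exposed to enolisation at C3 than 25; it would be carried on crude and cold.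

**Step 14.** Hydrogenolysis may go on to cleave the C9–O bond once the para oxygen of ring B is free, or reduce the aryl ketone. The product may also dehydrate on the catalyst support.

Fallback from 26, returning at 28: the order of the last two steps would be reversed. Hydrogenolysis of 26 (H2, Pd/C, EtOAc) with the silyl ether still on C9, where the benzylic C–O bond is shielded, would give the triphenol silyl ether F8. Bu4NF/AcOH in THF at 0 °C would then give 28. The price is that the free polyphenol meets fluoride in the last step.

## Further compounds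

F1 | step 11 | 3,5-bis(benzyloxy)-2-bromo-4-methoxy-6-methylphenyl (2S)-2-[(S)-[4-(benzyloxy)phenyl][(tert-butyldimethylsilyl)oxy]methyl]but-3-enoate | COc1c(OCc2ccccc2)c(Br)c(OC(=O)[C@H]([C@H](O[Si](C)(C)C(C)(C)C)c2ccc(OCc3ccccc3)cc2)C=C)c(C)c1OCc1ccccc1
F2 | step 3 | 3,5-bis(benzyloxy)-2-methylcyclohexa-2,5-diene-1,4-dione | CC1=C(OCc2ccccc2)C(=O)C(OCc2ccccc2)=CC1=O
F3 | step 3 | 2,6-bis(benzyloxy)-3-methylbenzene-1,4-diol | Cc1c(O)cc(OCc2ccccc2)c(O)c1OCc1ccccc1
F4 | step 3 | 3,5-bis(benzyloxy)-4-hydroxy-2-methylphenyl 2,2-dimethylpropanoate | Cc1c(OC(=O)C(C)(C)C)cc(OCc2ccccc2)c(O)c1OCc1ccccc1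
F5 | step 3 | 3,5-bis(benzyloxy)-4-methoxy-2-methylphenyl 2,2-dimethylpropanoate | COc1c(OCc2ccccc2)cc(OC(=O)C(C)(C)C)c(C)c1OCc1ccccc1
F6 | step 12 | (2S)-1-[2,4-bis(benzyloxy)-3-methoxy-5-methyl-6-[(triethylsilyl)oxy]phenyl]-2-[(S)-[4-(benzyloxy)phenyl][(tert-butyldimethylsilyl)oxy]methyl]but-3-en-1-one | COc1c(OCc2ccccc2)c(C)c(O[Si](CC)(CC)CC)c(c1OCc1ccccc1)C(=O)[C@H]([C@H](O[Si](C)(C)C(C)(C)C)c1ccc(OCc2ccccc2)cc1)C=C
F7 | step 12 | (2R)-3-[2,4-bis(benzyloxy)-3-methoxy-5-methyl-6-[(triethylsilyl)oxy]phenyl]-2-[(S)-[4-(benzyloxy)phenyl][(tert-butyldimethylsilyl)oxy]methyl]-3-oxopropanal | COc1c(OCc2ccccc2)c(C)c(O[Si](CC)(CC)CC)c(c1OCc1ccccc1)C(=O)[C@H]([C@H](O[Si](C)(C)C(C)(C)C)c1ccc(OCc2ccccc2)cc1)C=O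
F8 | step 14 | (2S,3R)-3-[(S)-[(tert-butyldimethylsilyl)oxy](4-hydroxyphenyl)methyl]-2,5,7-trihydroxy-6-methoxy-8-methyl-2,3-dihydro-4H-chromen-4-one | COc1c(O)c(C)c2c(c1O)C(=O)[C@H]([C@H](O[Si](C)(C)C(C)(C)C)c1ccc(O)cc1)[C@@H](O)O2
A1 | alternative 1 | 5-ethoxy-4-methoxy-2-methyl-3-(propan-2-yloxy)phenol | CCOc1cc(O)c(C)c(OC(C)C)c1OC
A2 | alternative 1 | 4-(1-ethoxyethenyl)-4-methoxy-2-methyl-3-(propan-2-yloxy)cyclobut-2-en-1-one | CCOC(=C)C1(OC)C(OC(C)C)=C(C)C1=O
A3 | alternative 1 | 5-ethoxy-4-methoxy-2-methyl-3-(propan-2-yloxy)hexa-1,3,5-trien-1-one | CCOC(=C)C(OC)=C(OC(C)C)C(C)=C=O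
A4 | alternative 2 | (2S,3R)-5,7-bis[(tert-butyldimethylsilyl)oxy]-3-[(S)-[(tert-butyldimethylsilyl)oxy]{4-[(tert-butyldimethylsilyl)oxy]phenyl}methyl]-2-hydroxy-6-methoxy-8-methyl-2,3-dihydro-4H-chromen-4-one | COc1c(O[Si](C)(C)C(C)(C)C)c(C)c2c(c1O[Si](C)(C)C(C)(C)C)C(=O)[C@H]([C@H](O[Si](C)(C)C(C)(C)C)c1ccc(O[Si](C)(C)C(C)(C)C)cc1)[C@@H](O)O2
A5 | alternative 2 | 5,7-bis[(tert-butyldimethylsilyl)oxy]-2-[(S)-[(tert-butyldimethylsilyl)oxy]{4-[(tert-butyldimethylsilyl)oxy]phenyl}methyl]-3-hydroperoxy-6-methoxy-4-methyl-2,3-dihydro-1H-inden-1-one (configuration at the ring carbon bearing the side chain as at C3 of the target) | COc1c(O[Si](C)(C)C(C)(C)C)c(C)c2c(c1O[Si](C)(C)C(C)(C)C)C(=O)[C@H]([C@H](O[Si](C)(C)C(C)(C)C)c1ccc(O[Si](C)(C)C(C)(C)C)cc1)C2OO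
A6 | alternative 3 | silylene-bridged tricyclic chromanone (target skeleton with O2 and O9 joined by di-tert-butylsilylene, phenols as tert-butyldimethylsilyl ethers, cis-fused at C2–C3) | COc1c(O[Si](C)(C)C(C)(C)C)c(C)c2c(c1O[Si](C)(C)C(C)(C)C)C(=O)[C@@H]3[C@@H](c4ccc(O[Si](C)(C)C(C)(C)C)cc4)O[Si](C(C)(C)C)(C(C)(C)C)O[C@@H]3O2
A7 | alternative 3 | 5,7-bis[(tert-butyldimethylsilyl)oxy]-6-methoxy-2,2,8-trimethyl-4H-1,3-benzodioxin-4-one | COc1c(O[Si](C)(C)C(C)(C)C)c(C)c2OC(C)(C)OC(=O)c2c1O[Si](C)(C)C(C)(C)C
A8 | alternative 3 | (4S)-2,2-di-tert-butyl-4-{4-[(tert-butyldimethylsilyl)oxy]phenyl}-4H-1,3,2-dioxasiline | CC(C)(C)[Si]1(C(C)(C)C)OC=C[C@@H](c2ccc(O[Si](C)(C)C(C)(C)C)cc2)O1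
A9 | alternative 3 | 3,5-bis[(tert-butyldimethylsilyl)oxy]-4-methoxy-2-methyl-6-(oxomethylidene)cyclohexa-2,4-dien-1-one | COC1=C(O[Si](C)(C)C(C)(C)C)C(=C=O)C(=O)C(C)=C1O[Si](C)(C)C(C)(C)C
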